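**Plan**

- Retrosynthesis: the acetate and the C11/C12 stereocentres go back to tetracyclic enone 31. The cyclohexane (C1, C10–C14) is opened at C12=C13, then the oxepane at O–C16, the C1–C14 bond, the oxonane at C4=C5, and the oxolane at O–C2 and C9–C10.
- Forward order of rings: oxolane (formal [3+2] of a vinylcyclopropane diester with an aldehyde), oxonane (ring-closing metathesis), then C1–C14 by Michael addition of a butyrolactone enolate, oxepane (etherification), cyclohexane last (ring-closing metathesis).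
- Enabling feature: the cyclohexane shares only C1–C10 with the oxolane and C1–C14 with the trans-fused oxepane. In the tricyclic tris-ether the C10 acyl and C14 vinyl groups sit syn on the exo face of adjacent carbons, so the C11–C12=C13 bridge closes easily, and C11 and C12 stay trigonal until they are set from the convex face.
- Stereochemistry: C6/C7 from catalytic syn-crotylboration; C2 from (R)-but-3-ene-1,2-diol (two inversions); C9 from the cis-selective [3+2]; C3 from chelate-controlled Grignard addition; C15 from (R)-4-methyloxolan-2-one, whose temporary lactone ring controls C14; C1/C10 from exo attack and protonation; C12 and C11 from convex-face hydrogenation and hydride reduction.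

Key step: step 22

Remark: intermediates are named with the skeleton numbering of the target (carbocycle C1–C10 with the O bridge C2–O–C9, ether C3–O–C16, C11–C13 closing the cyclohexane with C1, C10 and C14, C15 methyl-bearing); (R)-but-3-ene-1,2-diol and (R)-4-methyloxolan-2-one are taken as commercial.

**Route**

Step 1
Reactants: 1 (E)-but-2-enal; 2 (Z)-crotylboronic acid pinacol ester
Product: 3 (3R,4R,5E)-3-methylhepta-1,5-dien-4-ol
Conditions: (S)-TRIP [(S)-3,3'-bis(2,4,6-triisopropylphenyl)-BINOL hydrogen phosphate] (5 mol %), 4 Å MS, toluene, −30 °C; aq. NaHCO3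
Reagents that add atoms: none
Why: Chiral phosphoric acid-catalysed crotylboration through a closed chair transition state should give the syn product from the (Z)-boronate, with the catalyst enantiomer chosen to direct addition to the Si face of the aldehyde, which sets C6 and C7.

Step 2
Reactants: 3 (3R,4R,5E)-3-methylhepta-1,5-dien-4-ol
Product: 4 (3R,4R,5E)-4-methoxy-3-methylhepta-1,5-diene
Conditions: NaH, MeI, THF, 0 → 23 °C
Reagents that add atoms: iodomethane (CI)
Why: Williamson etherification of the secondary alkoxide with iodomethane touches no stereocentre.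

Step 3
Reactants: 4 (3R,4R,5E)-4-methoxy-3-methylhepta-1,5-diene
Product: 5 (3R,4S,5E)-4-methoxy-3-methylhept-5-en-1-ol
Conditions: 9-BBN (1.2 equiv), THF, 0 → 23 °C; then NaOH, H2O2, 0 °C
Reagents that add atoms: hydrogen peroxide (OO)
Why: Anti-Markovnikov hydroboration–oxidation with the bulky 9-BBN should take the terminal vinyl group and leave the 1,2-disubstituted allylic-ether alkene.

Step 4
Reactants: 5 (3R,4S,5E)-4-methoxy-3-methylhept-5-en-1-ol
Product: 6 (3R,4S,5E)-4-methoxy-3-methylhept-5-enal
Conditions: Dess–Martin periodinane, NaHCO3, CH2Cl2, 23 °C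
Reagents that add atoms: none
Why: Dess–Martin oxidation of the primary alcohol stops at the aldehyde, whose stereocentre is β and not epimerizable.

Step 5
Reactants: 7 (R)-but-3-ene-1,2-diol
Product: 9 (4R)-4-vinyl-1,3,2-dioxathiolane 2,2-dioxide, via cyclic sulfite 8 (not isolated)
Conditions: SOCl2, Et3N, CH2Cl2, 0 °C; then RuCl3 (0.5 mol %), NaIO4, MeCN/H2O, 0 °C, short contact time
Reagents that add atoms: thionyl chloride (O=S(Cl)Cl); sodium periodate ([Na+].[O-][I](=O)(=O)=O)
Why: Cyclic sulfite formation and ruthenium-catalysed oxidation to the cyclic sulfate activate both carbinol carbons without touching the stereocentre, sulfur oxidation being much faster than alkene cleavage.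

Step 6
Reactants: 9 (4R)-4-vinyl-1,3,2-dioxathiolane 2,2-dioxide; 10 dimethyl malonate
Product: 11 dimethyl (2R)-2-vinylcyclopropane-1,1-dicarboxylate
Conditions: NaH (2.2 equiv), THF, 0 → 65 °C
Reagents that add atoms: none
Why: Double alkylation of malonate by a cyclic sulfate (3-exo-tet closure) puts one SN2 inversion at the allylic carbon, so the (R)-diol should give the (R)-cyclopropane.

Step 7
Reactants: 6 (3R,4S,5E)-4-methoxy-3-methylhept-5-enal; 11 dimethyl (2R)-2-vinylcyclopropane-1,1-dicarboxylate
Product: 12 dimethyl (2S,5S)-5-ethenyl-2-[(2R,3S,4E)-3-methoxy-2-methylhex-4-en-1-yl]oxolane-3,3-dicarboxylate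
Conditions: Hf(OTf)4 (5 mol %), CH2Cl2, 23 °C
Reagents that add atoms: none
Why: Lewis acid-catalysed formal [3+2] cycloaddition of a donor–acceptor cyclopropane with an aldehyde: the carbonyl oxygen opens the activated ring at the vinyl-bearing carbon with inversion (sets C2) and the malonate closes on the oxocarbenium carbon through an envelope with both substituents pseudo-equatorial (sets C9, 2,5-cis).

Step 8
Reactants: 12 oxolane diester with C2 vinyl group
Product: 13 dimethyl (2S,5S)-5-acetyl-2-[(2R,3S,4E)-3-methoxy-2-methylhex-4-en-1-yl]oxolane-3,3-dicarboxylate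
Conditions: PdCl2 (10 mol %), CuCl (1 equiv), O2 (1 atm), DMF/H2O 7:1, 23 °C
Reagents that add atoms: water (O)
Why: Wacker oxidation should convert the terminal vinyl group into the methyl ketone (Markovnikov hydroxypalladation) far faster than it touches the internal propenyl group.

Step 9
Reactants: 13 oxolane methyl ketone
Product: 14 dimethyl (2S,5S)-5-[(2S)-2-hydroxybut-3-en-2-yl]-2-[(2R,3S,4E)-3-methoxy-2-methylhex-4-en-1-yl]oxolane-3,3-dicarboxylate
Conditions: CH2=CHMgBr (1.5 equiv), THF, −78 °C; sat. aq. NH4Cl at −78 °C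
Reagents that add atoms: vinylmagnesium bromide (C=C[Mg]Br)
Why: Chelation-controlled Grignard addition (Cram chelate between the ketone oxygen and the ring oxygen) should deliver the vinyl group to the face of the C2 hydrogen and set (3S), while the neopentyl diester is inert at −78 °C.

Step 10
Reactants: 14 oxolane diene (C3 vinyl, C6 propenyl)
Product: 15 dimethyl (2S,3S,4Z,6S,7R,9S)-3-hydroxy-6-methoxy-3,7-dimethyl-2,9-epoxycyclodec-4-ene-10,10-dicarboxylate
Conditions: second-generation Grubbs catalyst (10 mol %), CH2Cl2 (2 mM), 40 °C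
Reagents that add atoms: none
Why: Ring-closing metathesis with loss of propene should close the nine-membered oxonene as the Z alkene because the two alkenyl arms are held cis on the 2,5-positions of the oxolane.

Step 11
Reactants: 15 bicyclic oxonene diester
Product: 16 dimethyl (2S,3S,6R,7R,9S)-3-hydroxy-6-methoxy-3,7-dimethyl-2,9-epoxycyclodecane-10,10-dicarboxylate
Conditions: H2 (1 atm), PtO2 (5 mol %), EtOAc, 23 °C
Reagents that add atoms: none
Why: Heterogeneous hydrogenation of the only alkene over platinum avoids hydrogenolysis of the two allylic C–O bonds.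

Step 12
Reactants: 16 bicyclic tertiary alcohol
Product: 17 dimethyl (2S,3S,6R,7R,9S)-3-[(tert-butyldimethylsilyl)oxy]-6-methoxy-3,7-dimethyl-2,9-epoxycyclodecane-10,10-dicarboxylate
Conditions: TBSOTf (2 equiv), 2,6-lutidine (4 equiv), CH2Cl2, 0 → 23 °C
Reagents that add atoms: tert-butyldimethylsilyl trifluoromethanesulfonate (CC(C)(C)[Si](C)(C)OS(=O)(=O)C(F)(F)F)
Why: Silylation of the tertiary alcohol with the silyl triflate masks the C3 hydroxyl so that it cannot lactonize onto a C10 ester in the steps that follow.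

Step 13
Reactants: 17 silyl ether diester
Product: 18 methyl (2S,3S,6R,7R,9S)-3-[(tert-butyldimethylsilyl)oxy]-6-methoxy-3,7-dimethyl-2,9-epoxycyclodecane-10-carboxylate (C10 epimers)
Conditions: LiCl (3 equiv), H2O (2 equiv), DMSO, 150 °C
Reagents that add atoms: none
Why: Krapcho dealkoxycarbonylation removes one ester of the malonate, and the C10 epimer mixture is inconsequential because C10 becomes trigonal in step 14.

Step 14
Reactants: 18 monoester
Product: 21 methyl (2S,3S,6R,7R,9S)-3-[(tert-butyldimethylsilyl)oxy]-6-methoxy-3,7-dimethyl-2,9-epoxycyclodec-1(10)-ene-10-carboxylate, via α-phenylselanyl ester 19 (not isolated), via selenoxide 20 (not isolated)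
Conditions: LiN(i-Pr)2 (1.2 equiv), THF, −78 °C; PhSeBr; then 30% H2O2, pyridine, CH2Cl2, 0 → 23 °C
Reagents that add atoms: none
Why: α-Selenenylation of the ester enolate and syn elimination of the selenoxide should place the double bond toward C1, away from the oxygen-bearing C9, giving the 2,5-dihydrofuran-3-carboxylate.

Step 15
Reactants: 21 bicyclic enoate; 22 (4R)-4-methyloxolan-2-one
Product: 23 methyl (1S,2S,3S,6R,7R,9S,10R)-3-[(tert-butyldimethylsilyl)oxy]-6-methoxy-3,7-dimethyl-1-[(3S,4R)-4-methyl-2-oxooxolan-3-yl]-2,9-epoxycyclodecane-10-carboxylate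
Conditions: 22 (1.5 equiv), LiN(i-Pr)2 (1.55 equiv), THF, −78 °C; then 21, −78 → −40 °C; AcOH at −78 °C
Reagents that add atoms: none
Why: Michael addition of a lithium lactone enolate to an α,β-unsaturated ester: the enolate should react trans to its C15 methyl group (sets C14) on the exo face of C1, anti to the C2–C3 bond and the oxonane bridge (sets C1), and the ester enolate should be protonated anti to the new C1 substituent (sets C10).

Step 16
Reactants: 23 Michael adduct (lactone ester)
Product: 24 lactol: 23 with the lactone C13 carbonyl reduced to the hemiacetal (anomers)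
Conditions: disiamylborane (3 equiv, from BH3·THF and 2-methylbut-2-ene), THF, 0 → 23 °C; then H2O2, pH 7 buffer
Reagents that add atoms: none
Why: Disiamylborane reduction of a γ-lactone should stop at the lactol and leave the methyl ester untouched.

Step 17
Reactants: 24 lactol
Product: 25 methyl (1S,2S,3S,6R,7R,9S,10R)-3-[(tert-butyldimethylsilyl)oxy]-1-[(3S,4R)-5-hydroxy-4-methylpent-1-en-3-yl]-6-methoxy-3,7-dimethyl-2,9-epoxycyclodecane-10-carboxylate
Conditions: Ph3PCH3Br (4 equiv), KOt-Bu (3.8 equiv), THF, 0 °C; then 24, 0 → 23 °C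
Reagents that add atoms: methyltriphenylphosphonium bromide (C[P+](c1ccccc1)(c1ccccc1)c1ccccc1.[Br-])
Why: Wittig methylenation of the lactol through its open hydroxy aldehyde turns C13 into the vinyl group for the final ring closure and frees the C16 hydroxyl, which differentiates the two lactone carbons.

Step 18
Reactants: 25 silyl ether with C16 hydroxyl
Product: 26 diol: 25 with the C3 silyl ether cleaved (free tertiary C3–OH and primary C16–OH)
Conditions: HF·pyridine, pyridine/THF, 0 → 40 °C
Reagents that add atoms: none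
Why: Fluoride-mediated desilylation under buffered acidic conditions should leave the ester, the alkene and the C10 and C14 stereocentres alone.

Step 19
Reactants: 26 diol
Product: 28 tricyclic vinyl ester (1S,2S,3S,6R,7R,9S,10R,14S,15R) with the C3–O–C16 oxepane closed, via primary triflate 27 (not isolated)
Conditions: Tf2O (1.1 equiv), 2,6-lutidine (3 equiv), CH2Cl2, −78 → 23 °C
Reagents that add atoms: none
Why: Selective triflation of the primary C16 hydroxyl followed by intramolecular Williamson-type SN2 displacement by the tertiary C3 hydroxyl (7-exo-tet) should close the trans-fused oxepane without touching a stereocentre.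

Step 20
Reactants: 28 tricyclic vinyl ester
Product: 29 Weinreb amide: 28 with C10–CON(CH3)OCH3 in place of the methyl ester
Conditions: MeNH(OMe)·HCl (4 equiv), i-PrMgCl (8 equiv), THF, −20 → 0 °C
Reagents that add atoms: N,O-dimethylhydroxylamine hydrochloride (CNOC.Cl)
Why: Aminolysis of the ester by the magnesium amide of N,O-dimethylhydroxylamine is the standard Weinreb amide formation from hindered esters.

Step 21
Reactants: 29 Weinreb amide
Product: 30 isopropenyl ketone: C10–C(=O)–C(CH3)=CH2 and C14–CH=CH2 on the tricyclic tris-ether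
Conditions: CH2=C(CH3)MgBr (3 equiv), THF, 0 °C; then cold 1 M HCl
Reagents that add atoms: isopropenylmagnesium bromide (CC(=C)[Mg]Br)
Why: Grignard addition to a Weinreb amide stops at the ketone through the chelated tetrahedral intermediate and installs C12 with its methyl group.

Step 22
Reactants: 30 isopropenyl ketone diene
Product: 31 tetracyclic enone (1S,2S,3S,6R,7R,9S,10R,14S,15R): 11-oxo, C12=C13, C12 methyl
Conditions: second-generation Hoveyda–Grubbs catalyst (10 mol %), toluene (5 mM), 80 °C, N2 sparge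
Reagents that add atoms: none
Why: The ruthenium alkylidene loads on the monosubstituted C13 vinyl group and then undergoes intramolecular [2+2] cycloaddition and cycloreversion with the 1,1-disubstituted alkene of the isopropenyl ketone, releasing ethylene and forming the trisubstituted C12=C13 enone. The closest known reaction type is ring-closing metathesis of a terminal alkene with a methacryloyl-type alkene to give α-methyl cycloalkenones and α-methyl unsaturated lactones. It closes the six-membered carbocycle C1–C10–C11–C12–C13–C14 by the C12=C13 bond, cis-fused to the oxolane across C1–C10 and trans-fused to the oxepane across C1–C14, and this is the last ring to be formed. No stereocentre is created: C1, C10 and C14 are carried in from step 15, and the cis-fused enone formed here should present its convex face (that of H1 and H10) to hydrogen and hydride in steps 23 and 24, which set C12 and C11. The step needs cyclization to outrun cross-metathesis of the vinyl group, which is secured by the syn, exo placement of the C10 acyl and C14 alkenyl groups on adjacent carbons of the rigid tricyclic tris-ether; no selection among alkenes is needed because the C4=C5 alkene was hydrogenated in step 11.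

Step 23
Reactants: 31 tetracyclic enone
Product: 32 (12R)-11-ketone: 31 with C12=C13 saturated
Conditions: H2 (1 atm), 10% Pd/C, EtOAc, 23 °C
Reagents that add atoms: none
Why: Heterogeneous hydrogenation should add hydrogen from the convex face, anti to the axial C9 of the oxolane, so that H12 is syn to H1 and H10 and the methyl group goes to the concave face (12R).

Step 24
Reactants: 32 (12R)-11-ketone
Product: 33 (11R,12R)-11-alcohol
Conditions: NaBH4, MeOH, −40 → −20 °C, used directly after step 23
Reagents that add atoms: none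
Why: Hydride reduction from the same convex face (axial attack, the other face being blocked by C9 and the C12 methyl group) should give the equatorial (11R) alcohol cis to the methyl group, at a temperature that avoids epimerization at C12.

Step 25
Reactants: 33 (11R,12R)-11-alcohol
Product: 34 CNP0289153.2
Conditions: Ac2O, DMAP (cat.), pyridine, 23 °C
Reagents that add atoms: acetic anhydride (CC(=O)OC(C)=O)
Why: DMAP-catalysed acetylation of the secondary alcohol gives the target without touching any stereocentre.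

**Compound list**

1 | (E)-but-2-enal | C/C=C/C=O | starting material
2 | 2-[(Z)-but-2-en-1-yl]-4,4,5,5-tetramethyl-1,3,2-dioxaborolane | C/C=C\CB1OC(C)(C)C(C)(C)O1 | starting material
3 | (3R,4R,5E)-3-methylhepta-1,5-dien-4-ol | C/C=C/[C@@H](O)[C@H](C)C=C | intermediate
4 | (3R,4R,5E)-4-methoxy-3-methylhepta-1,5-diene | C/C=C/[C@@H](OC)[C@H](C)C=C | intermediate
5 | (3R,4S,5E)-4-methoxy-3-methylhept-5-en-1-ol | C/C=C/[C@@H](OC)[C@H](C)CCO | intermediate
6 | (3R,4S,5E)-4-methoxy-3-methylhept-5-enal | C/C=C/[C@@H](OC)[C@H](C)CC=O | intermediate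
7 | (R)-but-3-ene-1,2-diol | C=C[C@@H](O)CO | starting material
8 | (4R)-4-vinyl-1,3,2-dioxathiolane 2-oxide | C=C[C@@H]1COS(=O)O1 | intermediate
9 | (4R)-4-vinyl-1,3,2-dioxathiolane 2,2-dioxide | C=C[C@@H]1COS(=O)(=O)O1 | intermediate
10 | dimethyl malonate | COC(=O)CC(=O)OC | starting material
11 | dimethyl (2R)-2-vinylcyclopropane-1,1-dicarboxylate | C=C[C@H]1CC1(C(=O)OC)C(=O)OC | intermediate
12 | dimethyl (2S,5S)-5-ethenyl-2-[(2R,3S,4E)-3-methoxy-2-methylhex-4-en-1-yl]oxolane-3,3-dicarboxylate | C/C=C/[C@@H](OC)[C@H](C)C[C@@H]1O[C@H](C=C)CC1(C(=O)OC)C(=O)OC | intermediate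
13 | dimethyl (2S,5S)-5-acetyl-2-[(2R,3S,4E)-3-methoxy-2-methylhex-4-en-1-yl]oxolane-3,3-dicarboxylate | C/C=C/[C@@H](OC)[C@H](C)C[C@@H]1O[C@H](C(C)=O)CC1(C(=O)OC)C(=O)OC | intermediate
14 | dimethyl (2S,5S)-5-[(2S)-2-hydroxybut-3-en-2-yl]-2-[(2R,3S,4E)-3-methoxy-2-methylhex-4-en-1-yl]oxolane-3,3-dicarboxylate | C/C=C/[C@@H](OC)[C@H](C)C[C@@H]1O[C@H]([C@@](C)(O)C=C)CC1(C(=O)OC)C(=O)OC | intermediate
15 | dimethyl (2S,3S,4Z,6S,7R,9S)-3-hydroxy-6-methoxy-3,7-dimethyl-2,9-epoxycyclodec-4-ene-10,10-dicarboxylate | CO[C@@H]1/C=C\[C@](C)(O)[C@@H]2CC(C(=O)OC)(C(=O)OC)[C@H](C[C@H]1C)O2 | intermediate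
16 | dimethyl (2S,3S,6R,7R,9S)-3-hydroxy-6-methoxy-3,7-dimethyl-2,9-epoxycyclodecane-10,10-dicarboxylate | CO[C@@H]1CC[C@](C)(O)[C@@H]2CC(C(=O)OC)(C(=O)OC)[C@H](C[C@H]1C)O2 | intermediate
17 | dimethyl (2S,3S,6R,7R,9S)-3-[(tert-butyldimethylsilyl)oxy]-6-methoxy-3,7-dimethyl-2,9-epoxycyclodecane-10,10-dicarboxylate | CO[C@@H]1CC[C@](C)(O[Si](C)(C)C(C)(C)C)[C@@H]2CC(C(=O)OC)(C(=O)OC)[C@H](C[C@H]1C)O2 | intermediate
18 | methyl (2S,3S,6R,7R,9S)-3-[(tert-butyldimethylsilyl)oxy]-6-methoxy-3,7-dimethyl-2,9-epoxycyclodecane-10-carboxylate, C10 epimers | CO[C@@H]1CC[C@](C)(O[Si](C)(C)C(C)(C)C)[C@@H]2CC(C(=O)OC)[C@H](C[C@H]1C)O2 | intermediate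
19 | 10-(phenylselanyl) derivative of 18, C10 epimers | CO[C@@H]1CC[C@](C)(O[Si](C)(C)C(C)(C)C)[C@@H]2CC([Se]c3ccccc3)(C(=O)OC)[C@H](C[C@H]1C)O2 | intermediate
20 | 10-(phenylseleninyl) derivative of 18 | CO[C@@H]1CC[C@](C)(O[Si](C)(C)C(C)(C)C)[C@@H]2CC([Se](=O)c3ccccc3)(C(=O)OC)[C@H](C[C@H]1C)O2 | intermediate
21 | methyl (2S,3S,6R,7R,9S)-3-[(tert-butyldimethylsilyl)oxy]-6-methoxy-3,7-dimethyl-2,9-epoxycyclodec-1(10)-ene-10-carboxylate | CO[C@@H]1CC[C@](C)(O[Si](C)(C)C(C)(C)C)[C@@H]2C=C(C(=O)OC)[C@H](C[C@H]1C)O2 | intermediate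
22 | (4R)-4-methyloxolan-2-one | C[C@H]1COC(=O)C1 | starting material
23 | methyl (1S,2S,3S,6R,7R,9S,10R)-3-[(tert-butyldimethylsilyl)oxy]-6-methoxy-3,7-dimethyl-1-[(3S,4R)-4-methyl-2-oxooxolan-3-yl]-2,9-epoxycyclodecane-10-carboxylate | CO[C@@H]1CC[C@](C)(O[Si](C)(C)C(C)(C)C)[C@@H]2[C@@H]([C@H]3C(=O)OC[C@@H]3C)[C@@H](C(=O)OC)[C@H](C[C@H]1C)O2 | intermediate
24 | lactol of 23: 1-[(3S,4R)-2-hydroxy-4-methyloxolan-3-yl] analogue, anomers | CO[C@@H]1CC[C@](C)(O[Si](C)(C)C(C)(C)C)[C@@H]2[C@@H]([C@H]3C(O)OC[C@@H]3C)[C@@H](C(=O)OC)[C@H](C[C@H]1C)O2 | intermediate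
25 | methyl (1S,2S,3S,6R,7R,9S,10R)-3-[(tert-butyldimethylsilyl)oxy]-1-[(3S,4R)-5-hydroxy-4-methylpent-1-en-3-yl]-6-methoxy-3,7-dimethyl-2,9-epoxycyclodecane-10-carboxylate | CO[C@@H]1CC[C@](C)(O[Si](C)(C)C(C)(C)C)[C@@H]2[C@@H]([C@@H](C=C)[C@@H](C)CO)[C@@H](C(=O)OC)[C@H](C[C@H]1C)O2 | intermediate
26 | 3-hydroxy analogue of 25 (C3 tertiary alcohol, C16 primary alcohol) | CO[C@@H]1CC[C@](C)(O)[C@@H]2[C@@H]([C@@H](C=C)[C@@H](C)CO)[C@@H](C(=O)OC)[C@H](C[C@H]1C)O2 | intermediate
27 | C16 trifluoromethanesulfonate of 26 | CO[C@@H]1CC[C@](C)(O)[C@@H]2[C@@H]([C@@H](C=C)[C@@H](C)COS(=O)(=O)C(F)(F)F)[C@@H](C(=O)OC)[C@H](C[C@H]1C)O2 | intermediate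
28 | tricyclic vinyl ester (1S,2S,3S,6R,7R,9S,10R,14S,15R): oxolane, oxonane and C3–O–C16 oxepane closed, C14–CH=CH2, C10–CO2CH3 | CO[C@@H]1CC[C@]2(C)OC[C@H](C)[C@H](C=C)[C@H]3[C@@H](C(=O)OC)[C@H](C[C@H]1C)O[C@H]23 | intermediate
29 | Weinreb amide of 28 (C10–CON(CH3)OCH3) | CO[C@@H]1CC[C@]2(C)OC[C@H](C)[C@H](C=C)[C@H]3[C@@H](C(=O)N(C)OC)[C@H](C[C@H]1C)O[C@H]23 | intermediate
30 | isopropenyl ketone (C10–CO–C(CH3)=CH2, C14–CH=CH2) | CO[C@@H]1CC[C@]2(C)OC[C@H](C)[C@H](C=C)[C@H]3[C@@H](C(=O)C(C)=C)[C@H](C[C@H]1C)O[C@H]23 | intermediate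
31 | tetracyclic enone (1S,2S,3S,6R,7R,9S,10R,14S,15R), 11-oxo, C12=C13 | CO[C@@H]1CC[C@]2(C)OC[C@H](C)[C@@H]3C=C(C)C(=O)[C@@H]4[C@H]3[C@@H]2O[C@H]4C[C@H]1C | intermediate
32 | (12R)-11-ketone | CO[C@@H]1CC[C@]2(C)OC[C@H](C)[C@@H]3C[C@@H](C)C(=O)[C@@H]4[C@H]3[C@@H]2O[C@H]4C[C@H]1C | intermediate
33 | (11R,12R)-11-alcohol | CO[C@@H]1CC[C@]2(C)OC[C@H](C)[C@@H]3C[C@@H](C)[C@@H](O)[C@@H]4[C@H]3[C@@H]2O[C@H]4C[C@H]1C | intermediate
34 | CNP0289153.2, (1S,2S,3S,6R,7R,9S,10R,11R,12R,14S,15R)-11-acetate | CO[C@@H]1CC[C@]2(C)OC[C@H](C)[C@@H]3C[C@@H](C)[C@@H](OC(C)=O)[C@@H]4[C@H]3[C@@H]2O[C@H]4C[C@H]1C | target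

**Totals and risks**

Total step count: 25. Longest linear sequence: 23 steps (steps 1–4, then 7–25).

The three steps most likely to fail:

Step 15. Proton transfer from the γ-positions (C2–H, C9–H) of enoate 21 to the lactone enolate could outpace addition at the hindered β-carbon and lead to double-bond migration, and slow addition could erode facial control. The fallback sets out from 22, which is converted (LiN(i-Pr)2, Me3SiCl, THF, −78 °C) into the silyl ketene acetal trimethyl{[(4R)-4-methyl-4,5-dihydrofuran-2-yl]oxy}silane F1. F1 is added to 21 in a non-basic Mukaiyama–Michael reaction (TiCl4, CH2Cl2, −78 °C), and aqueous work-up returns to the route at 23.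

Step 19. The primary triflate could be consumed by elimination or by attack of the ester carbonyl or the vinyl group before the hindered tertiary hydroxyl closes the seven-membered ring. The fallback sets out from 26: chemoselective oxidation of the primary alcohol (TEMPO cat., PhI(OAc)2, CH2Cl2) gives the C16 hydroxy aldehyde F2. Reductive etherification of F2 (Et3SiH, Me3SiOTf, CH2Cl2, −78 °C; a cyclic oxocarbenium ion from the C3 hydroxyl and the aldehyde is reduced at C16) returns at 28.

Step 22. Turnover at the electron-poor 1,1-disubstituted alkene could be slow, so that catalyst decay and cross-metathesis through the vinyl group compete. The fallback sets out from 28: acylation of LiCH(CH3)P(O)(OMe)2 (THF, −78 °C) gives the β-ketophosphonate F3, and ozonolysis of the vinyl group (O3, CH2Cl2/MeOH, −78 °C; Me2S) gives the C13 aldehyde F4. An intramolecular Horner–Wadsworth–Emmons reaction of F4 (LiCl, i-Pr2NEt, MeCN, 23 °C) forms the same C12=C13 bond and returns at 31.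

**Further compounds**

F1 | step 15 | trimethyl{[(4R)-4-methyl-4,5-dihydrofuran-2-yl]oxy}silane | C[C@H]1COC(O[Si](C)(C)C)=C1
F2 | step 19 | C16 aldehyde of 26 (C3 hydroxyl free) | CO[C@@H]1CC[C@](C)(O)[C@@H]2[C@@H]([C@@H](C=C)[C@@H](C)C=O)[C@@H](C(=O)OC)[C@H](C[C@H]1C)O2
F3 | step 22 | β-ketophosphonate from 28 (C10–CO–CH(CH3)–P(O)(OCH3)2, C14 vinyl) | CO[C@@H]1CC[C@]2(C)OC[C@H](C)[C@H](C=C)[C@H]3[C@@H](C(=O)C(C)P(=O)(OC)OC)[C@H](C[C@H]1C)O[C@H]23
F4 | step 22 | C13 aldehyde of F3 | CO[C@@H]1CC[C@]2(C)OC[C@H](C)[C@H](C=O)[C@H]3[C@@H](C(=O)C(C)P(=O)(OC)OC)[C@H](C[C@H]1C)O[C@H]23
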